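**Plan**
Tetralone numbering: C1 ketone, C3 carbinol, C5 pyranonyl, C6 3-methylbutyl, C8 phenol; ring A = benzene, ring B = C1–C4/C4a/C8a, ring C = pyranone (primed atoms).
Cuts: ring C at O1'–C2' and C5'–C6' (back to a C5 formyl group and a dioxinone), ring A at C4a–C5 and C6–C7, then C8–C8a, and ring B at C1–C8a and C4–C4a.
Enabling feature: the C8 oxygen is para to the C5 carbon substituent on a benzene fused to a 5-oxygenated cyclohexenone (ring B), which is the pattern a 2-alkoxydiene and an acetylenic aldehyde give after cycloaddition and dehydrogenation.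
Forward order: ring B is made first from an acyclic hydroxy ester (cyclopropanol formation, ring expansion), ring A follows by [4+2] cycloaddition and aromatisation, ring C is built last on the C5 aldehyde, and two deprotections finish.
Stereochemistry: the single stereocentre C3 (R) comes from ethyl (S)-4-chloro-3-hydroxybutanoate and is never a reacting centre.

Key step: step 9

Assumption: the target carbinol ([C@@H] in the given SMILES) is read as R, and the aryl–pyranone bond is taken as freely rotating, so no axial descriptor is carried.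

**Route**

Step 1
Reactants: 1 ethyl (S)-4-chloro-3-hydroxybutanoate
Product: 2 ethyl (S)-3,4-epoxybutanoate
Conditions: Ag2O (1.2 equiv), DME, 60 °C, dark
Reagents that add atoms: none
Why: Silver-assisted halohydrin-to-epoxide closure (intramolecular Williamson etherification), in which Ag2O pulls off chloride while the C3 hydroxyl attacks C4, so the stereocentre is untouched and the neutral medium avoids β-elimination to the 4-hydroxycrotonate.

Step 2
Reactants: 2 ethyl (S)-3,4-epoxybutanoate
Product: 3 ethyl (R)-3-hydroxyhex-5-enoate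
Conditions: vinylmagnesium bromide (1.5 equiv), CuI (10 mol %), THF, −40 °C; aq. work-up
Reagents that add atoms: vinylmagnesium bromide, C=C[Mg]Br
Why: CuI-catalysed SN2 opening of the terminal epoxide at its unsubstituted carbon should outpace addition to the ester at low temperature; the carbinol carbon is not involved and its descriptor changes to R only through the CIP priorities.

Step 3
Reactants: 3 ethyl (R)-3-hydroxyhex-5-enoate
Product: 4 ethyl (R)-3-(tert-butyldimethylsilyloxy)hex-5-enoate
Conditions: TBSCl, imidazole, DMF, rt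
Reagents that add atoms: tert-butyldimethylsilyl chloride, CC(C)(C)[Si](C)(C)Cl
Why: Standard imidazole-promoted silylation of a secondary alcohol, giving an ether that survives the organometallic, oxidative and Lewis-acidic steps that follow.

Step 4
Reactants: 4 ethyl (R)-3-(tert-butyldimethylsilyloxy)hex-5-enoate
Product: 5 (3R)-3-(tert-butyldimethylsilyloxy)bicyclo[3.1.0]hexan-1-ol (cis-fused epimer pair at C1/C5)
Conditions: Ti(OiPr)4 (1.3 equiv), i-PrMgCl (2.6 equiv), Et2O, −45 → 0 °C; aq. work-up
Reagents that add atoms: none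
Why: Intramolecular Kulinkovich cyclopropanation, in which the propene complex of formally divalent titanium made from Ti(OiPr)4 and i-PrMgCl exchanges its alkene for the terminal alkene of 4 and the titanacyclopropane then acylates itself with the ester and closes to the cyclopropanol; the two new ring-fusion centres form without control and are both destroyed in step 5.

Step 5
Reactants: 5 (3R)-3-(tert-butyldimethylsilyloxy)bicyclo[3.1.0]hexan-1-ol
Product: 7 (R)-5-(tert-butyldimethylsilyloxy)cyclohex-2-enone, via chloroketone 6 (not isolated)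
Conditions: FeCl3 (2.2 equiv), DMF, 0 °C; crude 6, then NaOAc, MeOH, rt
Reagents that add atoms: none
Why: Saegusa-type FeCl3 oxidative ring expansion, in which the cyclopropanol is oxidised to an alkoxy radical that cleaves the internal cyclopropane bond to the secondary ring-expanded radical, chlorine transfer gives the β-chloroketone (chloride epimers, irrelevant), and NaOAc eliminates HCl into conjugation under conditions too mild to expel the β-silyloxy group.

Step 6
Reactants: 7 (R)-5-(tert-butyldimethylsilyloxy)cyclohex-2-enone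
Product: 8 (R)-5-(tert-butyldimethylsilyloxy)-2-iodocyclohex-2-enone
Conditions: I2 (1.5 equiv), pyridine, CH2Cl2, 0 °C → rt
Reagents that add atoms: iodine, II
Why: Johnson α-iodination of an enone (conjugate addition of pyridine, iodination of the enolate at C2, loss of pyridinium); the transient enolate lies on the side away from the silyloxy carbon, so no elimination path is opened and no stereocentre is formed.

Step 7
Reactants: 8 (R)-5-(tert-butyldimethylsilyloxy)-2-iodocyclohex-2-enone; 9 tributyl(1-ethoxyvinyl)stannane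
Product: 10 (R)-5-(tert-butyldimethylsilyloxy)-2-(1-ethoxyvinyl)cyclohex-2-enone
Conditions: 9 (1.2 equiv), Pd2(dba)3 (2.5 mol %), AsPh3 (10 mol %), CuI (10 mol %), NMP, rt; chromatography on Et3N-deactivated silica
Reagents that add atoms: none
Why: Stille cross-coupling, in which zerovalent palladium inserts into the vinyl C–I bond, CuI and the weakly bound AsPh3 speed transmetallation from tin at the hindered α-carbon, and the neutral conditions spare both the acid-labile enol ether and the β-silyloxy ketone.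

Step 8
Reactants: 11 5-methylhex-1-yne
Product: 13 6-methylhept-2-ynal, via lithium acetylide 12 (not isolated)
Conditions: n-BuLi, THF, −78 °C; DMF, −78 → 0 °C; reverse quench into cold aqueous phosphate buffer (pH 5)/MTBE
Reagents that add atoms: N,N-dimethylformamide, CN(C)C=O
Why: Formylation of a lithium acetylide with DMF, where the stable hemiaminal alkoxide releases the aldehyde only on the buffered reverse quench, which keeps dimethylamine from adding to the ynal.

Step 9
Reactants: 10 (R)-5-(tert-butyldimethylsilyloxy)-2-(1-ethoxyvinyl)cyclohex-2-enone; 13 6-methylhept-2-ynal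
Product: 15 (R)-7-(tert-butyldimethylsilyloxy)-4-ethoxy-2-(3-methylbutyl)-5-oxo-5,6,7,8-tetrahydronaphthalene-1-carbaldehyde, via cyclohexadiene adduct 14 (not isolated)
Conditions: 13 (2 equiv), toluene (1 M), BHT (cat.), 80 °C, sealed tube; then DDQ (1.2 equiv), rt
Reagents that add atoms: none
Why: A thermal, normal-electron-demand Diels–Alder reaction joins the s-cis diene of 10 (enol-ether alkene C7=C8 and enone alkene C8a=C4a) to the triple bond of 13 in a concerted, asynchronous transition state, and DDQ then removes the doubly allylic hydrogens at C4a and C7 of adduct 14 to give the benzene. The closest known reaction type is the cycloaddition of 2-alkoxy-1,3-dienes with acetylenic aldehydes followed by quinone dehydrogenation of the 1,4-cyclohexadiene. Ring A closes by intermolecular [4+2] cycloaddition, the two new σ bonds C4a–C5 and C6–C7 forming suprafacially on both partners. The only new stereocentre, C4a of 14, is erased on aromatisation, so facial selectivity relative to the C3 silyloxy group does not matter, and C3 lies outside the reacting atoms. The step needs regioselectivity (ethoxy para to formyl), which is secured because the largest HOMO coefficient of the diene sits on the enol-ether CH2 (C7) and the largest LUMO coefficient of the ynal on its β carbon (C6), a pairing reinforced by the enone β carbon C4a bonding to the ynal α carbon C5. The neutral, base-free medium keeps the β-silyloxy ketone from eliminating, and the 2,3-disubstituted diene, whose ring CH2 on C4a points outward, reaches the s-cis geometry without strain.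

Step 10
Reactants: 16 2,2,6-trimethyl-4H-1,3-dioxin-4-one
Product: 18 trimethyl[(2,2-dimethyl-4-methylidene-4H-1,3-dioxin-6-yl)oxy]silane, via lithium dienolate 17 (not isolated)
Conditions: LDA (1.1 equiv), THF, −78 °C; TMSCl, −78 °C → rt; used after bulb-to-bulb distillation
Reagents that add atoms: chlorotrimethylsilane, C[Si](C)(C)Cl
Why: Kinetic γ-deprotonation of the vinylogous ester and O-silylation of the resulting dienolate is the standard preparation of this silyl dienol ether.

Step 11
Reactants: 15 (R)-7-(tert-butyldimethylsilyloxy)-4-ethoxy-2-(3-methylbutyl)-5-oxo-5,6,7,8-tetrahydronaphthalene-1-carbaldehyde; 18 trimethyl[(2,2-dimethyl-4-methylidene-4H-1,3-dioxin-6-yl)oxy]silane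
Product: 19 6-{2-[(7R)-7-(tert-butyldimethylsilyloxy)-4-ethoxy-2-(3-methylbutyl)-5-oxo-5,6,7,8-tetrahydronaphthalen-1-yl]-2-hydroxyethyl}-2,2-dimethyl-4H-1,3-dioxin-4-one (carbinol epimers)
Conditions: 18 (2 equiv), BF3·OEt2 (1.2 equiv), CH2Cl2, −78 °C; H2O
Reagents that add atoms: none
Why: Vinylogous Mukaiyama aldol addition, γ-selective for this dienolate and chemoselective for the BF3-activated aldehyde over the aryl ketone, run without base so the β-silyloxy ketone is safe; the new carbinol centre forms without control and is removed by oxidation in step 12.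

Step 12
Reactants: 19 the δ-hydroxy dioxinone from step 11
Product: 20 6-{2-[(7R)-7-(tert-butyldimethylsilyloxy)-4-ethoxy-2-(3-methylbutyl)-5-oxo-5,6,7,8-tetrahydronaphthalen-1-yl]-2-oxoethyl}-2,2-dimethyl-4H-1,3-dioxin-4-one
Conditions: Dess–Martin periodinane (1.3 equiv), CH2Cl2, rt
Reagents that add atoms: none
Why: Dess–Martin oxidation of a secondary benzylic alcohol to the ketone under near-neutral conditions that leave the dioxinone, silyl ether and aryl ether alone.

Step 13
Reactants: 20 the β-keto dioxinone from step 12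
Product: 22 6-[(7R)-7-(tert-butyldimethylsilyloxy)-4-ethoxy-2-(3-methylbutyl)-5-oxo-5,6,7,8-tetrahydronaphthalen-1-yl]-4-hydroxy-2H-pyran-2-one, via acylketene 21 (not isolated)
Conditions: toluene (0.01 M), 110 °C
Reagents that add atoms: none
Why: Dioxinone thermolysis (retro-[4+2] loss of acetone) gives an acylketene that is captured by the enol oxygen of the neighbouring aryl ketone in a six-membered closure, and tautomerisation gives the 4-hydroxy-2-pyranone; this is the established route from 6-(2-oxoalkyl)dioxinones to such pyranones.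

Step 14
Reactants: 22 the ethyl ether pyranone from step 13
Product: 23 6-[(7R)-7-(tert-butyldimethylsilyloxy)-4-hydroxy-2-(3-methylbutyl)-5-oxo-5,6,7,8-tetrahydronaphthalen-1-yl]-4-hydroxy-2H-pyran-2-one
Conditions: BCl3 (3 equiv), CH2Cl2, −78 → −20 °C; H2O
Reagents that add atoms: none
Why: Chelation-assisted ether cleavage, in which BCl3 bridges the C1 carbonyl and the peri C8 ether oxygen and chloride then removes the ethyl group, should be selective for this position at low temperature, where the hindered secondary silyl ether is expected to persist.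

Step 15
Reactants: 23 the silyl ether from step 14
Product: 24 4-hydroxy-6-[(7R)-4,7-dihydroxy-2-(3-methylbutyl)-5-oxo-5,6,7,8-tetrahydronaphthalen-1-yl]-2H-pyran-2-one (target)
Conditions: 48% aq. HF, MeCN, 0 °C; pH 7 buffer work-up
Reagents that add atoms: none
Why: Fluoride-driven desilylation under mildly acidic conditions of the kind routinely used to unmask β-hydroxy ketones without dehydration, leaving the C3 configuration as installed in step 1.

**Compound list**
1 | ethyl (S)-4-chloro-3-hydroxybutanoate | ClC[C@@H](O)CC(=O)OCC | starting material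
2 | ethyl (S)-3,4-epoxybutanoate | C1[C@@H](O1)CC(=O)OCC | intermediate
3 | ethyl (R)-3-hydroxyhex-5-enoate | C=CC[C@@H](O)CC(=O)OCC | intermediate
4 | ethyl (R)-3-(tert-butyldimethylsilyloxy)hex-5-enoate | C=CC[C@@H](O[Si](C)(C)C(C)(C)C)CC(=O)OCC | intermediate
5 | (3R)-3-(tert-butyldimethylsilyloxy)bicyclo[3.1.0]hexan-1-ol, cis-fused, epimer pair at C1/C5 | OC12CC1C[C@@H](O[Si](C)(C)C(C)(C)C)C2 | intermediate
6 | 3-chloro-5-(tert-butyldimethylsilyloxy)cyclohexanone, silyloxy carbon S, chloride epimers | O=C1CC(Cl)C[C@@H](O[Si](C)(C)C(C)(C)C)C1 | intermediate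
7 | (R)-5-(tert-butyldimethylsilyloxy)cyclohex-2-enone | O=C1C=CC[C@@H](O[Si](C)(C)C(C)(C)C)C1 | intermediate
8 | (R)-5-(tert-butyldimethylsilyloxy)-2-iodocyclohex-2-enone | O=C1C(I)=CC[C@@H](O[Si](C)(C)C(C)(C)C)C1 | intermediate
9 | tributyl(1-ethoxyvinyl)stannane | CCCC[Sn](CCCC)(CCCC)C(=C)OCC | starting material
10 | (R)-5-(tert-butyldimethylsilyloxy)-2-(1-ethoxyvinyl)cyclohex-2-enone | C=C(OCC)C1=CC[C@@H](O[Si](C)(C)C(C)(C)C)CC1=O | intermediate
11 | 5-methylhex-1-yne | C#CCCC(C)C | starting material
12 | (5-methylhex-1-yn-1-yl)lithium | [Li]C#CCCC(C)C | intermediate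
13 | 6-methylhept-2-ynal | CC(C)CCC#CC=O | intermediate
14 | (7R)-7-(tert-butyldimethylsilyloxy)-4-ethoxy-2-(3-methylbutyl)-5-oxo-3,5,6,7,8,8a-hexahydronaphthalene-1-carbaldehyde, C8a epimers | CC(C)CCC1=C(C=O)C2C[C@@H](O[Si](C)(C)C(C)(C)C)CC(=O)C2=C(OCC)C1 | intermediate
15 | (R)-7-(tert-butyldimethylsilyloxy)-4-ethoxy-2-(3-methylbutyl)-5-oxo-5,6,7,8-tetrahydronaphthalene-1-carbaldehyde | CC(C)CCc1cc(OCC)c2c(c1C=O)C[C@@H](O[Si](C)(C)C(C)(C)C)CC2=O | intermediate
16 | 2,2,6-trimethyl-4H-1,3-dioxin-4-one | CC1=CC(=O)OC(C)(C)O1 | starting material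
17 | lithium 2,2-dimethyl-4-methylidene-4H-1,3-dioxin-6-olate | [Li+].C=C1C=C([O-])OC(C)(C)O1 | intermediate
18 | trimethyl[(2,2-dimethyl-4-methylidene-4H-1,3-dioxin-6-yl)oxy]silane | C=C1C=C(O[Si](C)(C)C)OC(C)(C)O1 | intermediate
19 | 6-{2-[(7R)-7-(tert-butyldimethylsilyloxy)-4-ethoxy-2-(3-methylbutyl)-5-oxo-5,6,7,8-tetrahydronaphthalen-1-yl]-2-hydroxyethyl}-2,2-dimethyl-4H-1,3-dioxin-4-one, carbinol epimers | CC(C)CCc1cc(OCC)c2c(c1C(O)CC1=CC(=O)OC(C)(C)O1)C[C@@H](O[Si](C)(C)C(C)(C)C)CC2=O | intermediate
20 | 6-{2-[(7R)-7-(tert-butyldimethylsilyloxy)-4-ethoxy-2-(3-methylbutyl)-5-oxo-5,6,7,8-tetrahydronaphthalen-1-yl]-2-oxoethyl}-2,2-dimethyl-4H-1,3-dioxin-4-one | CC(C)CCc1cc(OCC)c2c(c1C(=O)CC1=CC(=O)OC(C)(C)O1)C[C@@H](O[Si](C)(C)C(C)(C)C)CC2=O | intermediate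
21 | 5-[(7R)-7-(tert-butyldimethylsilyloxy)-4-ethoxy-2-(3-methylbutyl)-5-oxo-5,6,7,8-tetrahydronaphthalen-1-yl]pent-1-ene-1,3,5-trione (acylketene) | CC(C)CCc1cc(OCC)c2c(c1C(=O)CC(=O)C=C=O)C[C@@H](O[Si](C)(C)C(C)(C)C)CC2=O | intermediate
22 | 6-[(7R)-7-(tert-butyldimethylsilyloxy)-4-ethoxy-2-(3-methylbutyl)-5-oxo-5,6,7,8-tetrahydronaphthalen-1-yl]-4-hydroxy-2H-pyran-2-one | CC(C)CCc1cc(OCC)c2c(c1-c1cc(O)cc(=O)o1)C[C@@H](O[Si](C)(C)C(C)(C)C)CC2=O | intermediate
23 | 6-[(7R)-7-(tert-butyldimethylsilyloxy)-4-hydroxy-2-(3-methylbutyl)-5-oxo-5,6,7,8-tetrahydronaphthalen-1-yl]-4-hydroxy-2H-pyran-2-one | CC(C)CCc1cc(O)c2c(c1-c1cc(O)cc(=O)o1)C[C@@H](O[Si](C)(C)C(C)(C)C)CC2=O | intermediate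
24 | 4-hydroxy-6-[(7R)-4,7-dihydroxy-2-(3-methylbutyl)-5-oxo-5,6,7,8-tetrahydronaphthalen-1-yl]-2H-pyran-2-one | CC(C)CCc1cc(O)c2c(c1-c1cc(O)cc(=O)o1)C[C@@H](O)CC2=O | target

**Step count**
Total steps: 15. Longest linear sequence: 13 (steps 1–7, 9, 11–15); steps 8 and 10 make the two side fragments.

**Steps most likely to fail**

Step 9. The ketone conjugated to the C4a=C8a alkene lowers the diene HOMO, so the cycloaddition may be outrun by oligomerisation of the ynal, self-dimerisation of the diene or adventitious hydrolysis of its enol ether. The fallback takes C1 to the alcohol oxidation level, so that the diene is an ordinary electron-rich 1-vinylcyclohexene. It sets out from 8. Luche reduction (NaBH4, CeCl3·7H2O, MeOH, −78 °C) should give (5R)-5-(tert-butyldimethylsilyloxy)-2-iodocyclohex-2-en-1-ol F1 as C1 epimers of no consequence. Stille coupling with 9 under the conditions of step 7 should give (5R)-5-(tert-butyldimethylsilyloxy)-2-(1-ethoxyvinyl)cyclohex-2-en-1-ol F2. Cycloaddition with 13 in toluene should give (7R)-7-(tert-butyldimethylsilyloxy)-4-ethoxy-5-hydroxy-2-(3-methylbutyl)-3,5,6,7,8,8a-hexahydronaphthalene-1-carbaldehyde F3, which DDQ dehydrogenates in the same flask to (7R)-7-(tert-butyldimethylsilyloxy)-4-ethoxy-5-hydroxy-2-(3-methylbutyl)-5,6,7,8-tetrahydronaphthalene-1-carbaldehyde F4. Dess–Martin oxidation of the benzylic alcohol then returns to the route at 15.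

Step 14. BCl3, or the HCl released when it reacts with the acidic pyranone hydroxyl, may strip the silyl ether, after which the C3 oxygen can leave by β-elimination and ring B aromatises to a naphthol; alternatively the ethyl cleavage may stall. The fallback moves the dealkylation ahead of ring C construction, where no acidic hydroxyl is present and one equivalent of reagent at −78 °C should suffice, and carries the phenol on as its hydrogen-bonded chelate. It sets out from 15. BCl3 (1.1 equiv, CH2Cl2, −78 °C) should give (R)-7-(tert-butyldimethylsilyloxy)-4-hydroxy-2-(3-methylbutyl)-5-oxo-5,6,7,8-tetrahydronaphthalene-1-carbaldehyde F5. Mukaiyama aldol addition of 18 (BF3·OEt2) should give 6-{2-[(7R)-7-(tert-butyldimethylsilyloxy)-4-hydroxy-2-(3-methylbutyl)-5-oxo-5,6,7,8-tetrahydronaphthalen-1-yl]-2-hydroxyethyl}-2,2-dimethyl-4H-1,3-dioxin-4-one F6. Dess–Martin oxidation should give 6-{2-[(7R)-7-(tert-butyldimethylsilyloxy)-4-hydroxy-2-(3-methylbutyl)-5-oxo-5,6,7,8-tetrahydronaphthalen-1-yl]-2-oxoethyl}-2,2-dimethyl-4H-1,3-dioxin-4-one F7. Thermolysis in dilute toluene then proceeds through 5-[(7R)-7-(tert-butyldimethylsilyloxy)-4-hydroxy-2-(3-methylbutyl)-5-oxo-5,6,7,8-tetrahydronaphthalen-1-yl]pent-1-ene-1,3,5-trione F8 and returns to the route at 23.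

Step 11. Addition to the di-ortho-substituted aldehyde, deactivated by the para ethoxy group, may be slow enough that protodesilylation of the dienolate or Lewis-acid attack on the silyl ether takes over. The fallback attaches the dioxinone side chain to the dienophile before the cycloaddition, where the aldehyde is unhindered. It sets out from 13. Aldol addition of 18 (BF3·OEt2, CH2Cl2, −78 °C) should give 6-(2-hydroxy-7-methyloct-3-yn-1-yl)-2,2-dimethyl-4H-1,3-dioxin-4-one F9. Dess–Martin oxidation should give the ynone 2,2-dimethyl-6-(7-methyl-2-oxooct-3-yn-1-yl)-4H-1,3-dioxin-4-one F10. Cycloaddition with 10 (toluene, 70 °C, below the temperature at which the dioxinone opens) should give 6-{2-[(7R)-7-(tert-butyldimethylsilyloxy)-4-ethoxy-2-(3-methylbutyl)-5-oxo-3,5,6,7,8,8a-hexahydronaphthalen-1-yl]-2-oxoethyl}-2,2-dimethyl-4H-1,3-dioxin-4-one F11, and DDQ dehydrogenation of this adduct returns to the route at 20.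

Further compounds
F1 | step 9 | (5R)-5-(tert-butyldimethylsilyloxy)-2-iodocyclohex-2-en-1-ol | OC1C(I)=CC[C@@H](O[Si](C)(C)C(C)(C)C)C1
F2 | step 9 | (5R)-5-(tert-butyldimethylsilyloxy)-2-(1-ethoxyvinyl)cyclohex-2-en-1-ol | C=C(OCC)C1=CC[C@@H](O[Si](C)(C)C(C)(C)C)CC1O
F3 | step 9 | (7R)-7-(tert-butyldimethylsilyloxy)-4-ethoxy-5-hydroxy-2-(3-methylbutyl)-3,5,6,7,8,8a-hexahydronaphthalene-1-carbaldehyde | CC(C)CCC1=C(C=O)C2C[C@@H](O[Si](C)(C)C(C)(C)C)CC(O)C2=C(OCC)C1
F4 | step 9 | (7R)-7-(tert-butyldimethylsilyloxy)-4-ethoxy-5-hydroxy-2-(3-methylbutyl)-5,6,7,8-tetrahydronaphthalene-1-carbaldehyde | CC(C)CCc1cc(OCC)c2c(c1C=O)C[C@@H](O[Si](C)(C)C(C)(C)C)CC2O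
F5 | step 14 | (R)-7-(tert-butyldimethylsilyloxy)-4-hydroxy-2-(3-methylbutyl)-5-oxo-5,6,7,8-tetrahydronaphthalene-1-carbaldehyde | CC(C)CCc1cc(O)c2c(c1C=O)C[C@@H](O[Si](C)(C)C(C)(C)C)CC2=O
F6 | step 14 | 6-{2-[(7R)-7-(tert-butyldimethylsilyloxy)-4-hydroxy-2-(3-methylbutyl)-5-oxo-5,6,7,8-tetrahydronaphthalen-1-yl]-2-hydroxyethyl}-2,2-dimethyl-4H-1,3-dioxin-4-one | CC(C)CCc1cc(O)c2c(c1C(O)CC1=CC(=O)OC(C)(C)O1)C[C@@H](O[Si](C)(C)C(C)(C)C)CC2=O
F7 | step 14 | 6-{2-[(7R)-7-(tert-butyldimethylsilyloxy)-4-hydroxy-2-(3-methylbutyl)-5-oxo-5,6,7,8-tetrahydronaphthalen-1-yl]-2-oxoethyl}-2,2-dimethyl-4H-1,3-dioxin-4-one | CC(C)CCc1cc(O)c2c(c1C(=O)CC1=CC(=O)OC(C)(C)O1)C[C@@H](O[Si](C)(C)C(C)(C)C)CC2=O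
F8 | step 14 | 5-[(7R)-7-(tert-butyldimethylsilyloxy)-4-hydroxy-2-(3-methylbutyl)-5-oxo-5,6,7,8-tetrahydronaphthalen-1-yl]pent-1-ene-1,3,5-trione | CC(C)CCc1cc(O)c2c(c1C(=O)CC(=O)C=C=O)C[C@@H](O[Si](C)(C)C(C)(C)C)CC2=O
F9 | step 11 | 6-(2-hydroxy-7-methyloct-3-yn-1-yl)-2,2-dimethyl-4H-1,3-dioxin-4-one | CC(C)CCC#CC(O)CC1=CC(=O)OC(C)(C)O1
F10 | step 11 | 2,2-dimethyl-6-(7-methyl-2-oxooct-3-yn-1-yl)-4H-1,3-dioxin-4-one | CC(C)CCC#CC(=O)CC1=CC(=O)OC(C)(C)O1
F11 | step 11 | 6-{2-[(7R)-7-(tert-butyldimethylsilyloxy)-4-ethoxy-2-(3-methylbutyl)-5-oxo-3,5,6,7,8,8a-hexahydronaphthalen-1-yl]-2-oxoethyl}-2,2-dimethyl-4H-1,3-dioxin-4-one | CC(C)CCC1=C(C(=O)CC3=CC(=O)OC(C)(C)O3)C2C[C@@H](O[Si](C)(C)C(C)(C)C)CC(=O)C2=C(OCC)C1
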